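**Retrosynthetic overview**

- The target is a 2-methoxy-4-pyranone. Removing the methyl group from the C2 oxygen leads back to 6-[(10S)-10-acetoxyundecyl]-3,5-diethyl-4-hydroxy-2-pyranone.
- The strategy rests on the only ring (O1, C2–C6): C2–C3(ethyl)–C4 is an ethylmalonyl unit, and C5(ethyl)–C6–O1 is the enol of a propyl alkyl ketone. Cutting C4–C5 and O1–C2 gives ethylmalonyl dichloride and a regiodefined triethylsilyl enol ether, and this three-plus-three annulation forms the ring.
- The enol silane comes from 1,4-hydrosilylation of the propenyl ketone, which is made by Negishi acylation of the alkylzinc from (S)-11-iodoundecan-2-yl acetate with crotonoyl chloride.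
- The iodide comes from CuI-catalysed opening of (S)-propylene oxide by 8-chlorooctylmagnesium bromide (the source of the only stereocentre), followed by acetylation and Finkelstein exchange.

Key step: step 7

Remark on the chemistry: the geometry of the enol silane has no consequence for the annulation, because both of its sp2 carbons end up in the aromatic ring. The Z isomer is drawn because it is the one expected from the hydrosilylation.

**Route**

Step 1
Reactants: 1 1-bromo-8-chlorooctane; 2 (S)-propylene oxide
Product: 4 (S)-11-chloroundecan-2-ol, via 8-chlorooctylmagnesium bromide 3 (not isolated)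
Conditions: Mg turnings, THF, 40 °C; then CuI (10 mol %), 2, −30 → 0 °C; 1 M HCl work-up
Reagents that add atoms: none
Why: Mg inserts into the C–Br bond much faster than into C–Cl, and the CuI-catalysed Grignard opening of a terminal epoxide is an SN2 attack at the unsubstituted CH2, so the C–O bond at the stereocentre is never broken and the (S) configuration of 2 passes unchanged into 4.

Step 2
Reactants: 4 (S)-11-chloroundecan-2-ol
Product: 5 (S)-11-chloroundecan-2-yl acetate
Conditions: Ac2O, pyridine, DMAP (cat.), CH2Cl2, 0 °C → rt
Reagents that add atoms: acetic anhydride, CC(=O)OC(C)=O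
Why: DMAP-catalysed O-acylation of a secondary alcohol, which does not touch the stereocentre or the primary chloride.

Step 3
Reactants: 5 (S)-11-chloroundecan-2-yl acetate
Product: 6 (S)-11-iodoundecan-2-yl acetate
Conditions: NaI (3 equiv), 2-butanone, reflux
Reagents that add atoms: sodium iodide, [Na+].[I-]
Why: Finkelstein halide exchange at a primary chloride, driven by precipitation of NaCl, with the acetate and the stereocentre as spectators.

Step 4
Reactants: 6 (S)-11-iodoundecan-2-yl acetate; 7 (E)-but-2-enoyl chloride
Product: 9 (2E,14S)-14-acetoxypentadec-2-en-4-one, via alkylzinc iodide 8 (not isolated)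
Conditions: activated Zn dust, LiCl, THF, 40 °C; then 7, Pd(PPh3)4 (5 mol %), THF, 0 °C → rt
Reagents that add atoms: none
Why: Direct zinc insertion into the primary C–I bond gives an alkylzinc iodide that tolerates the acetate, and its Pd-catalysed coupling with an acid chloride (Negishi acylation) stops at the ketone and keeps the E double bond.

Step 5
Reactants: 9 (2E,14S)-14-acetoxypentadec-2-en-4-one
Product: 10 (2S,12Z)-12-(triethylsilyloxy)pentadec-12-en-2-yl acetate
Conditions: Et3SiH (1.2 equiv), RhCl(PPh3)3 (1 mol %), toluene, 50 °C; filtration through Et3N-deactivated silica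
Reagents that add atoms: triethylsilane, CC[SiH](CC)CC
Why: RhCl(PPh3)3-catalysed hydrosilylation of an α,β-unsaturated ketone with a monohydrosilane is a 1,4-addition (H to the β-carbon, Si to oxygen) through the s-cis enone, which places the enol double bond on the propyl side only and should give mainly the Z isomer.

Step 6
Reactants: 11 ethylmalonic acid
Product: 12 ethylmalonyl dichloride
Conditions: SOCl2 (neat, excess), 50–60 °C; distillation under reduced pressure
Reagents that add atoms: thionyl chloride, ClS(Cl)=O
Why: Standard conversion of a malonic acid into its dichloride with thionyl chloride, with the volatile product purified by distillation and used fresh.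

Step 7
Reactants: 10 (2S,12Z)-12-(triethylsilyloxy)pentadec-12-en-2-yl acetate; 12 ethylmalonyl dichloride
Product: 14 6-[(10S)-10-acetoxyundecyl]-3,5-diethyl-4-hydroxy-2H-pyran-2-one, via acyclic diketo acid chloride 13 (not isolated)
Conditions: 12 (1.2 equiv), Et2O, −78 °C → rt, 16 h, exclusion of moisture
Reagents that add atoms: none
Why: The dichloride, or the chlorocarbonyl(ethyl)ketene formed from it by loss of HCl, acylates the nucleophilic enol carbon of 10 (the future C5) with loss of Et3SiCl to form C4–C5; the resulting 1,3-diketone 13 enolises toward the future C6, and that enol oxygen attacks the remaining acid chloride to form O1–C2. The closest known reaction type is the condensation of malonyl dichlorides or chlorocarbonylketenes with silyl enol ethers and ketones to give 4-hydroxy-2-pyranones. The single ring closes by a 6-exo-trig lactonisation, and tautomerisation then gives the aromatic hydroxypyranone. No new stereocentre is formed, and the remote (S)-acetoxy centre is not involved. The step needs regioselectivity between two nearly identical α-methylenes of the parent ketone, and this is secured entirely by the position of the enol double bond fixed in step 5; C-acylation is favoured over O-acylation because only the C-acylated material can go on to the stable aromatic lactone. The acetate tolerates the acidic, non-nucleophilic medium.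

Step 8
Reactants: 14 6-[(10S)-10-acetoxyundecyl]-3,5-diethyl-4-hydroxy-2H-pyran-2-one
Product: 16 the target 6-[(10S)-10-acetoxyundecyl]-3,5-diethyl-2-methoxy-4H-pyran-4-one, via 2-methoxypyrylium triflate 15 (not isolated)
Conditions: MeOTf (1.5 equiv), CH2Cl2, rt; then saturated aqueous NaHCO3
Reagents that add atoms: methyl trifluoromethanesulfonate, COS(=O)(=O)C(F)(F)F
Why: A hard methylating agent attacks the neutral hydroxypyranone at the lactone carbonyl oxygen, the basic site remote from the acidic proton, to give the 4-hydroxy-2-methoxypyrylium salt, and deprotonation of its 4-OH on basic work-up releases the 2-methoxy-4-pyranone (known regioselective O-methylation of 4-hydroxy-2-pyranones).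

**Compound list**

1 | 1-bromo-8-chlorooctane | ClCCCCCCCCBr | starting material
2 | (S)-propylene oxide | C[C@H]1CO1 | starting material
3 | 8-chlorooctylmagnesium bromide | ClCCCCCCCC[Mg]Br | intermediate
4 | (S)-11-chloroundecan-2-ol | C[C@H](O)CCCCCCCCCCl | intermediate
5 | (S)-11-chloroundecan-2-yl acetate | C[C@H](OC(C)=O)CCCCCCCCCCl | intermediate
6 | (S)-11-iodoundecan-2-yl acetate | C[C@H](OC(C)=O)CCCCCCCCCI | intermediate
7 | (E)-but-2-enoyl chloride (crotonoyl chloride) | C/C=C/C(=O)Cl | starting material
8 | [(10S)-10-acetoxyundecyl]zinc iodide | C[C@H](OC(C)=O)CCCCCCCCC[Zn]I | intermediate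
9 | (2E,14S)-14-acetoxypentadec-2-en-4-one | C/C=C/C(=O)CCCCCCCCC[C@H](C)OC(C)=O | intermediate
10 | (2S,12Z)-12-(triethylsilyloxy)pentadec-12-en-2-yl acetate | CC/C=C(\O[Si](CC)(CC)CC)CCCCCCCCC[C@H](C)OC(C)=O | intermediate
11 | ethylmalonic acid | CCC(C(=O)O)C(=O)O | starting material
12 | ethylmalonyl dichloride | CCC(C(=O)Cl)C(=O)Cl | intermediate
13 | (15S)-15-acetoxy-2,4-diethyl-3,5-dioxohexadecanoyl chloride (mixture of C2/C4 epimers and enol forms) | CCC(C(=O)Cl)C(=O)C(CC)C(=O)CCCCCCCCC[C@H](C)OC(C)=O | intermediate
14 | 6-[(10S)-10-acetoxyundecyl]-3,5-diethyl-4-hydroxy-2H-pyran-2-one | CCc1c(O)c(CC)c(CCCCCCCCC[C@H](C)OC(C)=O)oc1=O | intermediate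
15 | 6-[(10S)-10-acetoxyundecyl]-3,5-diethyl-4-hydroxy-2-methoxypyrylium trifluoromethanesulfonate | CCc1c(O)c(CC)c(CCCCCCCCC[C@H](C)OC(C)=O)[o+]c1OC.[O-]S(=O)(=O)C(F)(F)F | intermediate
16 | 6-[(10S)-10-acetoxyundecyl]-3,5-diethyl-2-methoxy-4H-pyran-4-one | CCc1c(CCCCCCCCC[C@H](C)OC(C)=O)oc(OC)c(CC)c1=O | target

**Step count**

Total steps: 8. Longest linear sequence: 7 (steps 1, 2, 3, 4, 5, 7, 8); step 6 is a one-step branch.

**Steps most likely to fail**

1. Step 7. The HCl set free may protodesilylate the enol silane before C-acylation, which releases the free ketone and erases the regiochemical information; O-acylation and self-condensation of the ketene may also compete. Fallback, from 10 back to 14: the two bond formations are separated. Enol silane 10 is C-acylated under ZnCl2 mediation (Et2O/CH2Cl2, 0 °C → rt) with ethyl 2-(chlorocarbonyl)butanoate F1, prepared from 2-(ethoxycarbonyl)butanoic acid and oxalyl chloride. This mono-acid chloride sets free no HCl in the C–C bond-forming event and should give ethyl (15S)-15-acetoxy-2,4-diethyl-3,5-dioxohexadecanoate F2. DBU in toluene at 80 °C then closes the lactone with loss of ethanol and returns to the route at 14.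

2. Step 8. Methylation may occur in part at the 4-hydroxyl oxygen instead of the lactone carbonyl oxygen, and acid set free may cleave the acetate. Fallback, from 10 to 16: the methoxy group is carried in as a methyl ester before ring closure, so no ambident pyranone has to be methylated. Enol silane 10 is acylated (ZnCl2, as above) with methyl 2-(chlorocarbonyl)butanoate F3 to give methyl (15S)-15-acetoxy-2,4-diethyl-3,5-dioxohexadecanoate F4. Cyclodehydration with PPh3/CCl4 in THF at rt (Appel-type activation of the δ-keto enol, then attack of the ester carbonyl oxygen) should give the 2-methoxy-4-pyranone 16 directly.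

3. Step 5. Competing 1,2-hydrosilylation of the carbonyl group, or hydrolysis of the enol silane during isolation, would lower the regiochemical purity of 10. Fallback, from 6 back to 10: hydride delivery is replaced by carbon delivery. Alkylzinc iodide 8, made from 6 as in step 4, is acylated with acryloyl chloride (Pd(PPh3)4, THF) to give (S)-13-acetoxytetradec-1-en-3-one F5. Me2CuLi with Et3SiCl in THF at −78 °C then adds a methyl group to the vinyl terminus and traps the enolate on oxygen, which returns to the route at 10 with the same enol double bond position.

**Further compounds**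

F1 | step 7 | ethyl 2-(chlorocarbonyl)butanoate | CCOC(=O)C(CC)C(=O)Cl
F2 | step 7 | ethyl (15S)-15-acetoxy-2,4-diethyl-3,5-dioxohexadecanoate | CCOC(=O)C(CC)C(=O)C(CC)C(=O)CCCCCCCCC[C@H](C)OC(C)=O
F3 | step 8 | methyl 2-(chlorocarbonyl)butanoate | COC(=O)C(CC)C(=O)Cl
F4 | step 8 | methyl (15S)-15-acetoxy-2,4-diethyl-3,5-dioxohexadecanoate | COC(=O)C(CC)C(=O)C(CC)C(=O)CCCCCCCCC[C@H](C)OC(C)=O
F5 | step 5 | (S)-13-acetoxytetradec-1-en-3-one | C=CC(=O)CCCCCCCCC[C@H](C)OC(C)=O
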